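The constants you sent stand at 20 °C, and your hunch that the warmest flask must lead reads them as they stand, so I carry them to each temperature first.

    substrate → side product (k1 = 0.019 s⁻¹, Ea1 = 88.0 kJ mol⁻¹)
    target ⇌ isomer of the product (K2 = 0.86, k2 = 0.026 s⁻¹, Ea2 = 73.0 kJ mol⁻¹, ΔH2 = 24.0 kJ mol⁻¹)
    substrate + reagent ⇌ target (K3 = 340 L mol⁻¹, k3 = 140 L mol⁻¹ s⁻¹, Ea3 = 39.0 kJ mol⁻¹, ΔH3 = −25.0 kJ mol⁻¹)
    (constants at 20 °C)

| setting | dawn | dusk | spring |
|---|---|---|---|
| substrate | 2.0 mM | 2.0 mM | 2.0 mM |
| reagent | 3.00 mM | 3.00 mM | 3.00 mM |
| temperature | −40 °C | 20 °C | −10 °C |
| time | 20 s | 20 s | 20 s |

- which flask leads in amount of target, in percent of the substrate charged ("all alike" within 1.5 percentage points) (dawn / dusk / spring / all alike)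
- how much target is there at the end, in percent of the substrate charged: dawn
- how much target is there at the end, in percent of the substrate charged: dusk
- how much target is there at the end, in percent of the substrate charged: spring

- constants are those at 20 °C; use the activation energies and enthalpies for any other temperature

Substrate is the limiting reagent (2.0 mM against 3.00 mM of reagent), so I count target as a fraction of its charge and solve the two ends separately. For dawn the cold end gives 0.137. I call this number the reach: the addition step's forward rate constant at the flask's temperature, times the reagent charge, times the time. It is a pseudo-first-order exposure. If I hold reagent at its charge and set the back step aside, the unreacted fraction is e to the minus reach, so I reckon dawn at 12.8% target.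

The warm end is the ceiling, the equilibrium fraction that the addition step allows from the two charges. In dusk the ceiling is 42.3% and the reach is 8.40, far beyond that ceiling, so I expect dusk to get there early and then lose target to the side paths, whose rate constants times the time come to 0.380 and 0.520. I treat that ceiling as a roof and reckon no further.

Spring lies where the ends join. In spring the equilibrium constant of the addition step rises to 1090 L mol⁻¹, the ceiling to 65.0%, and the reach is 1.36. As a rough join for spring, I let target climb at the reach's slope and bend to the ceiling, which gives 56.9%. The relaxation half-life of target and isomer by that step alone, both ways together, is 177 s in spring, long against the 20 s of the run. So I bet on spring, ahead of both dusk's roof and dawn, against your hunch.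

The forecast also names spring, with 12.2% for dawn, 29.1% for dusk and 53.5% for spring, which is lower than my spring figure. Its ground: “Each flask is set by the addition step, with the side reactions mattering only when warm.”

The simulation puts spring first at 53.2%, with dusk at 29.1% and dawn at 12.2%, so the forecast holds within tolerance. At the end spring holds 0.398% side product and 0.590% isomer, while dusk holds 18.9% and 12.7%. The reach gave dawn 12.8% against that 12.2%. A flask like spring kept at −35 °C has a reach of 0.209, which gives 18.9% target. That flask reads 17.6% target, with 82.4% of the substrate still there.

(The rate constants belong to no real substance.)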